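In a one-step world a flask is a queue: each catalyst works through its share of substrate, and the clock says when the queue is empty.

| flask | substrate | free catalyst | remark | time |
|---|---|---|---|---|
| south-east | 1.3 M | 1.9 mM | run made earlier |  |
| green | 0.60 M | 1.9 mM |  | 40 min |
| blue | 1.2 M | 1.9 mM |  | 40 min |
| amber | 0.60 M | 0.60 mM |  | 40 min |
| violet | 1.2 M | 0.60 mM |  | 40 min |

south-east run (percent of the substrate charged)

| time / min | target / % | substrate / % |
|---|---|---|
| 1.33 | 6.1 | 94.3 |
| 4.00 | 17.7 | 82.5 |
| 6.00 | 26.1 | 74.0 |
| 10.0 | 41.1 | 58.2 |
| 15.0 | 58.0 | 38.8 |

(each reading ± 0.3 percentage points)

* all flasks from highest to lowest amount of target, in percent of the substrate charged, at 40 min (green / blue / amber / violet)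
* the amount of target, in percent of the substrate charged of the flask you put first, at 40 min
* the amount of target, in percent of the substrate charged of the flask you put last, at 40 min

- no earlier run changes the charge of free catalyst; that part of a forecast is a guess

What do you read from the south-east run? Substrate falls nearly in a straight line, so I count turnovers. From 4.00 min to 10.0 min the pace is f = 27.7 min⁻¹, the turnover pace: moles of substrate used per minute per mole of catalyst charged, the turnover frequency.

What does f buy? The clearing time τ, the charge ratio of substrate to catalyst divided by f: green 11.4 min, blue 22.8 min, amber 36.1 min, violet 72.2 min. Violet's τ is longer than the 40 min allowed, so my reckoning puts its target near 55.4%, while amber's τ is just shorter.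

Where is that weak? In the catalyst and in the balance. No earlier run changes the catalyst charge, so scaling by it is a guess. And at 15.0 min the south-east balance is 3.20% short, against a scatter of 0.3 percentage points.

So what do you commit to? If that gap is a loss that goes on after clearing, my reckoning gives green 28.6 min of it after τ and blue 17.2 min. One gap can't size that loss, so I put amber first and leave the other places open.

The forecast gives amber > violet > blue > green, with 74% at the top and 37% at the bottom, reading the gap as “target being consumed further once it competes with substrate”.

The flask gives amber > blue > green > violet: amber 75.9%, blue 67.5%, green 55.6%, violet 53.5%.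

    substrate + free catalyst ⇌ catalyst intermediate A (K = 56.7 L mol⁻¹, k = 4.54 L mol⁻¹ s⁻¹)
    catalyst intermediate A → catalyst intermediate B (k = 0.604 s⁻¹)
    catalyst intermediate B ⇌ free catalyst + target (K = 1.65 M, k = 7.96 s⁻¹)
    target + free catalyst ⇌ isomer of the product + free catalyst, rate k4*[free catalyst]*[target] forward; the back reaction follows from the equilibrium constant (K = 1.17, k = 0.366 L mol⁻¹ s⁻¹)

In amber at 16.5 min, the half-life of target by the forward loss to isomer of the product alone is 190 min, long against the 40 min of the run. At 40.0 min amber holds 8.09% isomer of the product beside 75.9% target and 16% substrate, although its τ of 36.1 min has passed. The pace f leaves 44.6% substrate in violet at 40.0 min, where the flask shows 44%. For amber read at 10 min, f leaves 72.3% substrate, and that flask shows 73.7%.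

The readings were computed from invented constants, and the scatter is random.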